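All runs were computed with constants of no real substance; noise was put on by code.

Slowness is something we can choose here: [G], temperature and time can each be turned down, and we ask what each does to D at the end.

all flasks: X 0.050 M

| run | G | temperature | remark | time |
|---|---|---|---|---|
| spring | 0.015 M | 10 °C | run made earlier |  |
| autumn | 0.022 M | 21 °C | run made earlier |  |
| north-west | 0.0300 M |  | at 5 °C until 8.0 min, from then on at 25 °C | 12 min |
| south | 0.0300 M | 5 °C |  | 12 min |
| north | 0.0300 M | 25 °C |  | 12 min |

- spring (time / min: D / %, X / %): 2.50: 6.7, 77.3; 5.00: 11.9, 64.4; 8.00: 13.9, 56.9; 10.0: 17.9, 51.9; 12.0: 17.7, 49.8; 15.0: 15.7, 48.2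
- autumn (time / min: D / %, X / %): 1.00: 7.6, 74.9; 2.50: 19.0, 53.4; 4.00: 20.1, 40.8; 5.00: 20.3, 37.2; 6.00: 21.1, 31.1

(readings scatter by 1 percentage point)

- the best flask by amount of D, in percent of the X charged; "all alike" if 1.5 percentage points covers them all (north-west / south / north / all alike)
- amount of D at the end, in percent of the X charged, north-west
- amount of D at the end, in percent of the X charged, south
- amount of D at the end, in percent of the X charged, north



1. [G]. By hand, each G takes some X, so with X held at its charge, more G should take X further. In spring, X reads 49.8% at 12.0 min and 48.2% at 15.0 min, with G charged equal to 30.0% of X. The last reading gives 1.73, and this number, read with the scatter of the readings, is X lost per G charged; we call it the capacity. We read G as the limiting reagent in spring.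

2. Used at 0.0300 M with X at 0.050 M, the capacity allows a loss of 104% of X, about the whole charge. So we expect these flasks to differ in what the lost X became.

3. Temperature. By hand, warmth speeds the steps, though not necessarily alike. In autumn, warmer and richer in G, X falls 22 percentage points between 2.50 min and 6.00 min, while D rises 2.1 points. In spring, X falls 13 points between 2.50 min and 5.00 min, while D rises 5.2 points.

4. Time. By hand, longer means more X lost. But spring D reads 17.9% at 10.0 min and 15.7% at 15.0 min, a hint of decline at a scatter of 1 point. We lean towards south, without a figure for D.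

5. The forecast chooses north-west, with 24% there, 23% in south and 20% in north: “North-west's late heating converts more X, with little time for decay.”

6. The flasks give 22.6% in north-west, 28.2% in south and 14.0% in north, so the best is south.

    X + G → Z + J (k = 16.5 M⁻¹ min⁻¹, Ea = 37.0 kJ mol⁻¹)
    Z ⇌ D (K = 6.13, k = 2.79 min⁻¹, Ea = 84.0 kJ mol⁻¹, ΔH = −21.0 kJ mol⁻¹)
    Z ⇌ L (K = 120, k = 0.935 min⁻¹, Ea = 72.0 kJ mol⁻¹, ΔH = −5.00 kJ mol⁻¹)
    D → E (k = 3.53 × 10⁻⁴ min⁻¹, Ea = 110 kJ mol⁻¹)
    X + J → Q (k = 21.3 M⁻¹ min⁻¹, Ea = 60.0 kJ mol⁻¹)
    (constants at 25 °C)

7. In north, at 25 °C, the half-life of D by D → E is 32.7 h, far longer than the 12 min of the flask, and striking out that step hardly moves D there. Yet in north, D goes from 21.9% at 6.00 min to 14.0% at 12.0 min, while L goes from 25.2% to 37.4%. The capacity gave north a loss of 104% of X; the flask has lost 95.9% of X by 12.0 min, with 11% of the G charge left.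

8. Take north-west with 0.12 M of X. The capacity allows a loss of 43.2% of X, so G is limiting and about 56.8% of X should stay. The computed flask holds 50.1% of X, somewhat less, with G at 0.0412% of its charge and D at 10.4%.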